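The route rests on cutting the pyrrole ring of the indole at N1–C2 and C3–C3a. C2 (the brominated carbon) and C3 (bearing the CH2NMe2 arm) are the two carbons of an unsymmetrical alkyne. A palladium-catalysed heteroannulation of an ortho-iodoaniline with a silyl-capped propargylamine should therefore form both bonds and the five-membered ring in one operation, with silicon at C2 as a stand-in for bromine and the side chain already at its amine level. The precursor pair is 4,5-dibromo-2-iodo-N-methylaniline, which carries the N1 methyl group and the future C5 and C6 bromines, and N,N-dimethyl-3-(triethylsilyl)prop-2-yn-1-amine. Ipso-bromodesilylation and N-oxidation then finish the target.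

Key step: step 4

Remark: the target has no stereocentre; the amine oxide is taken as the free N+–O− zwitterion, not a salt or hydrate.

Step 1
Reactants: 1 3,4-dibromoaniline
Product: 2 4,5-dibromo-2-iodoaniline
Conditions: NIS (1.0 equiv), AcOH, rt, dark
Reagents that add atoms: N-iodosuccinimide, O=C1CCC(=O)N1I
Why: Electrophilic aromatic iodination of an aniline: the para position is blocked by bromine and the ortho position flanked by the C3 bromine is hindered, so iodine should enter at C6, which becomes C2 of the product.

Step 2
Reactants: 2 4,5-dibromo-2-iodoaniline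
Product: 4 4,5-dibromo-2-iodo-N-methylaniline, via N-(methoxymethyl)aniline 3 (not isolated)
Conditions: (CH2O)n, NaOMe, MeOH, 60 °C; then NaBH4, 60 °C
Reagents that add atoms: paraformaldehyde (as formaldehyde), C=O
Why: Reductive mono-N-methylation through a hemiaminal ether: methoxide-mediated condensation with formaldehyde stops at the N-(methoxymethyl)aniline, whose N-methylene imine is reduced by NaBH4, so a second methyl group cannot enter and borohydride leaves the three aryl halides untouched.

Step 3
Reactants: 5 N,N-dimethylprop-2-yn-1-amine; 6 chlorotriethylsilane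
Product: 8 N,N-dimethyl-3-(triethylsilyl)prop-2-yn-1-amine, via lithium acetylide 7 (not isolated)
Conditions: n-BuLi, THF, −78 °C; then Et3SiCl, −78 °C to rt
Reagents that add atoms: none
Why: Deprotonation of the terminal alkyne by n-BuLi and C-silylation of the lithium acetylide by the chlorosilane, a standard alkyne silylation in which the tertiary amine is inert.

Step 4
Reactants: 4 4,5-dibromo-2-iodo-N-methylaniline; 8 N,N-dimethyl-3-(triethylsilyl)prop-2-yn-1-amine (2 equiv)
Product: 9 1-[5,6-dibromo-1-methyl-2-(triethylsilyl)-1H-indol-3-yl]-N,N-dimethylmethanamine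
Conditions: Pd(OAc)2 (5 mol %), LiCl (1 equiv), K2CO3 (3 equiv), DMF, 90 °C
Reagents that add atoms: none
Why: Zerovalent palladium generated in situ from Pd(OAc)2 inserts into the C–I bond of 4, the arylpalladium species adds syn across the alkyne of 8 so that the aryl carbon bonds to the aminomethyl-bearing alkyne carbon (C3–C3a) and palladium ends on the silyl-bearing carbon, the N-methylamino group then displaces halide on palladium, and C–N reductive elimination from the six-membered azapalladacycle forms N1–C2. The closest known reaction type is the Larock heteroannulation of 2-iodoanilines with silyl-substituted internal alkynes, which places silicon at C2. The pyrrole ring is closed as a [3+2] annulation in which the aniline supplies N1, C7a and C3a and the alkyne supplies C2 and C3, the ring-closing event being the reductive elimination. No stereocenter is formed. Regioselectivity is secured by the bulk of the triethylsilyl group, which stays away from the aryl group during insertion and so ends next to nitrogen, and chemoselectivity for C–I over the two C–Br bonds by the much faster oxidative addition of the iodide under phosphine-free conditions at moderate temperature. K2CO3 takes up the hydrogen iodide and LiCl keeps the catalyst as a soluble chloride-ligated species, while the tertiary amine and the C–Si bond are spectators.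

Step 5
Reactants: 9 1-[5,6-dibromo-1-methyl-2-(triethylsilyl)-1H-indol-3-yl]-N,N-dimethylmethanamine
Product: 12 1-(2,5,6-tribromo-1-methyl-1H-indol-3-yl)-N,N-dimethylmethanamine, via silylindole ammonium trifluoroacetate 10 (not isolated), via bromoindole ammonium trifluoroacetate 11 (not isolated)
Conditions: TFA (1.1 equiv), CH2Cl2, 0 °C; then NBS (1.05 equiv), 0 °C; aq. NaHCO3 work-up
Reagents that add atoms: N-bromosuccinimide, O=C1CCC(=O)N1Br
Why: Electrophilic ipso-bromodesilylation of a 2-silylindole: bromine adds at the silicon-bearing C2 (cation stabilised by the C–Si bond) and silicon is lost, while prior protonation removes the nitrogen lone pair that would otherwise be brominated or would expel the side chain as an iminium ion; the benzo ring, deactivated by two bromines, should not react.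

Step 6
Reactants: 12 1-(2,5,6-tribromo-1-methyl-1H-indol-3-yl)-N,N-dimethylmethanamine
Product: 13 1-(2,5,6-tribromo-1-methyl-1H-indol-3-yl)-N,N-dimethylmethanamine N-oxide
Conditions: mCPBA (1.0 equiv), CH2Cl2, −20 to 0 °C; filtration through basic Al2O3 (CH2Cl2/MeOH), evaporation without heating
Reagents that add atoms: mCPBA (3-chloroperoxybenzoic acid), OOC(=O)c1cccc(Cl)c1
Why: Peracid N-oxidation of a tertiary amine: the aliphatic NMe2 nitrogen is by far the most nucleophilic site, the indole C2–C3 bond being deactivated by the bromines, so one equivalent of peracid at low temperature should stop at the amine oxide, which has no β-hydrogen for Cope elimination.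

Compound list
1 | 3,4-dibromoaniline | Nc1ccc(Br)c(Br)c1 | starting material
2 | 4,5-dibromo-2-iodoaniline | Nc1cc(Br)c(Br)cc1I | intermediate
3 | 4,5-dibromo-2-iodo-N-(methoxymethyl)aniline (formed in the flask) | COCNc1cc(Br)c(Br)cc1I | intermediate
4 | 4,5-dibromo-2-iodo-N-methylaniline | CNc1cc(Br)c(Br)cc1I | intermediate
5 | N,N-dimethylprop-2-yn-1-amine | CN(C)CC#C | starting material
6 | chlorotriethylsilane | CC[Si](Cl)(CC)CC | starting material
7 | lithium 3-(dimethylamino)prop-1-yn-1-ide (lithium acetylide, formed in the flask) | [Li]C#CCN(C)C | intermediate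
8 | N,N-dimethyl-3-(triethylsilyl)prop-2-yn-1-amine | CC[Si](CC)(CC)C#CCN(C)C | intermediate
9 | 1-[5,6-dibromo-1-methyl-2-(triethylsilyl)-1H-indol-3-yl]-N,N-dimethylmethanamine | CC[Si](CC)(CC)c1c(CN(C)C)c2cc(Br)c(Br)cc2n1C | intermediate
10 | {[5,6-dibromo-1-methyl-2-(triethylsilyl)-1H-indol-3-yl]methyl}dimethylammonium trifluoroacetate (formed in the flask) | CC[Si](CC)(CC)c1c(C[NH+](C)C)c2cc(Br)c(Br)cc2n1C.[O-]C(=O)C(F)(F)F | intermediate
11 | dimethyl[(2,5,6-tribromo-1-methyl-1H-indol-3-yl)methyl]ammonium trifluoroacetate (formed in the flask) | Cn1c(Br)c(C[NH+](C)C)c2cc(Br)c(Br)cc21.[O-]C(=O)C(F)(F)F | intermediate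
12 | 1-(2,5,6-tribromo-1-methyl-1H-indol-3-yl)-N,N-dimethylmethanamine | Cn1c(Br)c(CN(C)C)c2cc(Br)c(Br)cc21 | intermediate
13 | 1-(2,5,6-tribromo-1-methyl-1H-indol-3-yl)-N,N-dimethylmethanamine N-oxide | Cn1c(Br)c(C[N+](C)(C)[O-])c2cc(Br)c(Br)cc21 | target

Total step count: 6. Longest linear sequence: 5 steps (steps 1, 2, 4, 5, 6); the alkyne branch (step 3) joins at step 4.

Steps most likely to fail

1. Step 4. Palladium may start to insert into the C–Br bonds (oligomers, loss of bromine), the tertiary amine may tie up the catalyst, or the alkyne may lose silicon under hot carbonate so that insertion loses its regiocontrol. The fallback sets out from 4 and builds the ring stepwise. Sonogashira coupling of 4 with ethynyltrimethylsilane at room temperature (PdCl2(PPh3)2, CuI, Et3N), where only the iodide should react, would give 4,5-dibromo-N-methyl-2-[(trimethylsilyl)ethynyl]aniline F1. K2CO3 in MeOH would remove silicon to give 4,5-dibromo-2-ethynyl-N-methylaniline F2. CuI in DMF at 100 °C would close the ring by 5-endo-dig hydroamination to 5,6-dibromo-1-methyl-1H-indole F3. A Mannich reaction (aqueous Me2NH, aqueous CH2O, AcOH) would put the side chain on C3, giving 1-(5,6-dibromo-1-methyl-1H-indol-3-yl)-N,N-dimethylmethanamine F4. TFA would convert this into [(5,6-dibromo-1-methyl-1H-indol-3-yl)methyl]dimethylammonium trifluoroacetate F5, and NBS in CH2Cl2 would brominate the free C2 position of this 3-substituted indole. The fallback comes back to the route at 11, which gives 12 on the NaHCO3 work-up of step 5.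

2. Step 5. Electrophilic bromine may attack C3 and expel the side chain, may oxidise the amine if protonation is incomplete, or may brominate the benzo ring a second time. Acid-induced loss of silicon before bromination would be tolerable, since the C2–H compound should be brominated at C2 by the same reagent. The fallback sets out from 4 and carries C3 at the aldehyde level, so that no amine is present when bromine is introduced. Heteroannulation of 4 with commercial 3-(trimethylsilyl)prop-2-yn-1-ol (C[Si](C)(C)C#CCO) under the conditions of step 4 would give [5,6-dibromo-1-methyl-2-(trimethylsilyl)-1H-indol-3-yl]methanol F6. MnO2 in CH2Cl2 would oxidise it to 5,6-dibromo-1-methyl-2-(trimethylsilyl)-1H-indole-3-carbaldehyde F7. Ipso-bromodesilylation with NBS (or Br2) in CH2Cl2 would give 2,5,6-tribromo-1-methyl-1H-indole-3-carbaldehyde F8. Reductive amination with Me2NH and NaBH(OAc)3 in 1,2-dichloroethane at room temperature comes back to the route at 12.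

3. Step 6. The peracid may over-oxidise the indole C2–C3 bond, or the N-oxide may be lost on isolation through heterolysis of the benzylic C–N bond or a thermal 1,2-shift of the indolylmethyl group from nitrogen to oxygen. The fallback sets out from 12 and uses no oxidant: the N–O bond is brought in ready-made. MeI in THF would quaternise 12 to trimethyl[(2,5,6-tribromo-1-methyl-1H-indol-3-yl)methyl]ammonium iodide F9. Displacement of trimethylamine by the nitrogen of N,N-dimethylhydroxylamine (from its hydrochloride and K2CO3, MeCN, 40 °C) would give hydroxydimethyl[(2,5,6-tribromo-1-methyl-1H-indol-3-yl)methyl]ammonium iodide F10. The carbonate present would deprotonate it, and the fallback comes back to the route at 13.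

Further compounds
F1 | step 4 | 4,5-dibromo-N-methyl-2-[(trimethylsilyl)ethynyl]aniline | CNc1cc(Br)c(Br)cc1C#C[Si](C)(C)C
F2 | step 4 | 4,5-dibromo-2-ethynyl-N-methylaniline | CNc1cc(Br)c(Br)cc1C#C
F3 | step 4 | 5,6-dibromo-1-methyl-1H-indole | Cn1ccc2cc(Br)c(Br)cc21
F4 | step 4 | 1-(5,6-dibromo-1-methyl-1H-indol-3-yl)-N,N-dimethylmethanamine | CN(C)Cc1cn(C)c2cc(Br)c(Br)cc12
F5 | step 4 | [(5,6-dibromo-1-methyl-1H-indol-3-yl)methyl]dimethylammonium trifluoroacetate | C[NH+](C)Cc1cn(C)c2cc(Br)c(Br)cc12.[O-]C(=O)C(F)(F)F
F6 | step 5 | [5,6-dibromo-1-methyl-2-(trimethylsilyl)-1H-indol-3-yl]methanol | C[Si](C)(C)c1c(CO)c2cc(Br)c(Br)cc2n1C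
F7 | step 5 | 5,6-dibromo-1-methyl-2-(trimethylsilyl)-1H-indole-3-carbaldehyde | C[Si](C)(C)c1c(C=O)c2cc(Br)c(Br)cc2n1C
F8 | step 5 | 2,5,6-tribromo-1-methyl-1H-indole-3-carbaldehyde | Cn1c(Br)c(C=O)c2cc(Br)c(Br)cc21
F9 | step 6 | trimethyl[(2,5,6-tribromo-1-methyl-1H-indol-3-yl)methyl]ammonium iodide | Cn1c(Br)c(C[N+](C)(C)C)c2cc(Br)c(Br)cc21.[I-]
F10 | step 6 | hydroxydimethyl[(2,5,6-tribromo-1-methyl-1H-indol-3-yl)methyl]ammonium iodide | Cn1c(Br)c(C[N+](C)(C)O)c2cc(Br)c(Br)cc21.[I-]
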